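**Strategy**

Everything rests on making benzene ring A of the dihydrobenzofuran (C3a, C4, C5, C6, C7, C7a) from an open-chain diazo enone and ethoxyethyne. The feature exploited is that ring A bears oxygen on C7a and on C6, meta to one another, with the C3 carbon chain on C3a beside the C7a oxygen, which is what annulation of a vinylketene with an ynol ether gives regiospecifically. In one operation the step forms the ring and sets all three substituents. Its precursor is an (E)-α'-diazo enone whose allylic carbon carries the (S)-diol as an acetonide. C5 acetylation, BCl3 unmasking, Mitsunobu closure with inversion and Claisen–Schmidt condensation finish the target.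

Key step: step 5

Assumption: 1 and 21 are taken as purchasable, 1 as the single (S) enantiomer; atom labels (O1, C2, C3, C3a, C4 to C7, C7a) are those of the dihydrobenzofuran in the target.

**Route**

Step 1
Reactants: 1 (S)-2-(oxiran-2-yl)propan-2-ol; 2 vinylmagnesium bromide
Product: 3 (3S)-2-methylhex-5-ene-2,3-diol
Conditions: 2 (2.5 equiv), CuBr·SMe2 (10 mol%), THF, −40 to 0 °C; then H2O
Reagents that add atoms: none
Why: Copper-catalysed SN2 opening of the terminal epoxide by the vinyl Grignard reagent should occur at the unhindered CH2 (one equivalent is spent on the hydroxyl), and since no bond to the stereocentre is made or broken the (S) centre of 1 is carried over unchanged.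

Step 2
Reactants: 3 (3S)-2-methylhex-5-ene-2,3-diol
Product: 4 (4S)-2,2,5,5-tetramethyl-4-(prop-2-en-1-yl)-1,3-dioxolane
Conditions: Me2C(OMe)2, PPTS (cat.), CH2Cl2, rt
Reagents that add atoms: 2,2-dimethoxypropane, COC(C)(C)OC
Why: Acid-catalysed transketalisation (acetonide formation) of the 1,2-diol, driven by loss of methanol, should mask both hydroxyls against the later enolate, diazo and ketene chemistry.

Step 3
Reactants: 4 (4S)-2,2,5,5-tetramethyl-4-(prop-2-en-1-yl)-1,3-dioxolane; 5 but-3-en-2-one
Product: 6 (3E)-5-[(4S)-2,2,5,5-tetramethyl-1,3-dioxolan-4-yl]pent-3-en-2-one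
Conditions: 5 (3 equiv), second-generation Grubbs catalyst RuCl2(=CHPh)(H2IMes)(PCy3) (3 mol%), CH2Cl2, 40 °C
Reagents that add atoms: none
Why: Olefin cross-metathesis of a terminal alkene with an electron-poor enone that is slow to homodimerise should give the conjugated (E)-enone under thermodynamic control, the ketal being inert to the ruthenium carbene.

Step 4
Reactants: 6 (3E)-5-[(4S)-2,2,5,5-tetramethyl-1,3-dioxolan-4-yl]pent-3-en-2-one
Product: 8 (3E)-1-diazo-5-[(4S)-2,2,5,5-tetramethyl-1,3-dioxolan-4-yl]pent-3-en-2-one, via trifluoroacetyl diketone 7 (not isolated)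
Conditions: LiN(SiMe3)2 (1.1 equiv), THF, −78 °C; CF3CO2CH2CF3; AcOH; then 4-AcNHC6H4SO2N3, Et3N, H2O (1 equiv), MeCN, rt
Reagents that add atoms: 2,2,2-trifluoroethyl trifluoroacetate, O=C(OCC(F)(F)F)C(F)(F)F (trifluoroacetyl group of 7); 4-acetamidobenzenesulfonyl azide, CC(=O)Nc1ccc(cc1)S(=O)(=O)N=[N+]=[N-] (N2 unit of 8)
Why: Detrifluoroacetylative diazo transfer (a Regitz-type transfer to an activated ketone) should work because the hindered amide base enolises the methyl group kinetically, Claisen trifluoroacetylation gives 7, and azide transfer with loss of the trifluoroacetyl group as the N-sulfonyl amide leaves the diazomethyl ketone with the (E)-alkene intact.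

Step 5
Reactants: 8 (3E)-1-diazo-5-[(4S)-2,2,5,5-tetramethyl-1,3-dioxolan-4-yl]pent-3-en-2-one; 9 ethoxyethyne
Product: 14 5-ethoxy-2-{[(4S)-2,2,5,5-tetramethyl-1,3-dioxolan-4-yl]methyl}phenol, via vinylketene 10 (not isolated), via vinylcyclobutenone 11 (not isolated), via dienylketene 12 (not isolated), via cyclohexadienone 13 (not isolated)
Conditions: 9 (3 equiv), ClCH2CH2Cl, hν (254 nm), 20 °C; excess 9 removed in vacuo; toluene, 80 °C
Reagents that add atoms: none
Why: Light drives loss of N2 from 8 and the alkenyl substituent moves from the carbonyl carbon to the carbene carbon (Wolff rearrangement, which makes C4–C5) to give vinylketene 10, which adds the ynol ether across its C=C bond in a (2+2) cycloaddition (making C7a–C7 and C5–C6) to give 11; on warming, conrotatory 4π opening of 11 cleaves the former C7a–C5 bond and gives dienylketene 12. Ring A is then closed by thermal disrotatory 6π electrocyclisation of 12 (making C7a–C3a) to 13, whose enolisation gives the phenol. The closest known reaction type is the photochemical Wolff version of the Danheiser benzannulation of α'-diazo enones with heteroatom-substituted alkynes. No stereocentre is created, and the (4S) centre lies outside the reacting π-system and should pass through unchanged. The selectivity needed is regiochemical: the nucleophilic unsubstituted alkyne carbon bonds to the electrophilic ketene carbon, which puts ethoxy meta to the new hydroxyl, and closure onto the (E)-alkene terminus puts the side chain ortho to it. With both side-chain oxygens tied up in the ketal no hydroxyl can intercept a ketene, and stripping the excess alkyne before heating avoids its retro-ene breakdown.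

Step 6
Reactants: 14 5-ethoxy-2-{[(4S)-2,2,5,5-tetramethyl-1,3-dioxolan-4-yl]methyl}phenol
Product: 15 4-bromo-5-ethoxy-2-{[(4S)-2,2,5,5-tetramethyl-1,3-dioxolan-4-yl]methyl}phenol
Conditions: NBS (1.0 equiv), MeCN, −20 to 0 °C, dark
Reagents that add atoms: N-bromosuccinimide, O=C1CCC(=O)N1Br
Why: Electrophilic aromatic bromination should go to the carbon para to the free hydroxyl and ortho to ethoxy (the future C5), the only doubly activated position not flanked by both oxygens, under neutral conditions that spare the acetonide.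

Step 7
Reactants: 15 4-bromo-5-ethoxy-2-{[(4S)-2,2,5,5-tetramethyl-1,3-dioxolan-4-yl]methyl}phenol; 16 N-methoxy-N-methylacetamide
Product: 18 1-(2-ethoxy-4-hydroxy-5-{[(4S)-2,2,5,5-tetramethyl-1,3-dioxolan-4-yl]methyl}phenyl)ethan-1-one, via dilithio phenoxide 17 (not isolated)
Conditions: n-BuLi (2.2 equiv), THF, −78 °C; 16 (1.5 equiv), −78 to 0 °C; AcOH
Reagents that add atoms: none
Why: Deprotonation of the phenol and bromine–lithium exchange give an aryllithium that the Weinreb amide should acylate once only (stable chelated tetrahedral adduct), installing the acetyl group without any Lewis acid that would open the acetonide.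

Step 8
Reactants: 18 1-(2-ethoxy-4-hydroxy-5-{[(4S)-2,2,5,5-tetramethyl-1,3-dioxolan-4-yl]methyl}phenyl)ethan-1-one
Product: 19 1-{5-[(2S)-2,3-dihydroxy-3-methylbutyl]-2,4-dihydroxyphenyl}ethan-1-one
Conditions: BCl3 (4 equiv), CH2Cl2, −78 to 0 °C; then H2O, 1 M HCl, THF, rt
Reagents that add atoms: none
Why: Chelation-assisted ether cleavage should remove the ethyl group because BCl3 held between the ketone oxygen and the ortho ethoxy oxygen delivers chloride to the ethyl carbon, while the same reagent opens the acetonide and keeps the diol tied to boron as a cyclic ester (so the tertiary C–O bond is not ionised) until the acidic work-up releases it with the (S) centre untouched.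

Step 9
Reactants: 19 1-{5-[(2S)-2,3-dihydroxy-3-methylbutyl]-2,4-dihydroxyphenyl}ethan-1-one
Product: 20 1-[(2R)-6-hydroxy-2-(2-hydroxypropan-2-yl)-2,3-dihydro-1-benzofuran-5-yl]ethan-1-one
Conditions: PPh3 (1.5 equiv), DIAD (1.5 equiv), THF, 0 °C to rt
Reagents that add atoms: none
Why: Intramolecular Mitsunobu etherification should close O1–C2 because the acidic phenol para to the acetyl group is deprotonated, the secondary hydroxyl is activated as its oxyphosphonium and displaced 5-exo-tet with inversion, turning (S) into (2R), while the tertiary hydroxyl cannot be displaced and the hydrogen-bonded phenol ortho to the ketone cannot reach.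

Step 10
Reactants: 20 1-[(2R)-6-hydroxy-2-(2-hydroxypropan-2-yl)-2,3-dihydro-1-benzofuran-5-yl]ethan-1-one; 21 2,2-dimethyl-3,4-dihydro-2H-chromene-6-carbaldehyde
Product: 22 (2E)-3-(2,2-dimethyl-3,4-dihydro-2H-chromen-6-yl)-1-[(2R)-6-hydroxy-2-(2-hydroxypropan-2-yl)-2,3-dihydro-1-benzofuran-5-yl]prop-2-en-1-one
Conditions: 21 (1.2 equiv), KOH (aq., excess), EtOH, rt; then 1 M HCl to pH 5
Reagents that add atoms: none
Why: Claisen–Schmidt condensation of the methyl ketone with the non-enolisable aldehyde should give the thermodynamically preferred (E)-chalcone, and C2 carries no acidic hydrogen, so the (2R) centre is not at risk in base.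

**Compound list**

1 | (S)-2-(oxiran-2-yl)propan-2-ol | CC(C)(O)[C@@H]1CO1 | starting material
2 | vinylmagnesium bromide | C=C[Mg]Br | starting material
3 | (3S)-2-methylhex-5-ene-2,3-diol | C=CC[C@H](O)C(C)(C)O | intermediate
4 | (4S)-2,2,5,5-tetramethyl-4-(prop-2-en-1-yl)-1,3-dioxolane | C=CC[C@@H]1OC(C)(C)OC1(C)C | intermediate
5 | but-3-en-2-one (methyl vinyl ketone) | CC(=O)C=C | starting material
6 | (3E)-5-[(4S)-2,2,5,5-tetramethyl-1,3-dioxolan-4-yl]pent-3-en-2-one | CC(=O)/C=C/C[C@@H]1OC(C)(C)OC1(C)C | intermediate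
7 | (5E)-1,1,1-trifluoro-7-[(4S)-2,2,5,5-tetramethyl-1,3-dioxolan-4-yl]hept-5-ene-2,4-dione | O=C(CC(=O)C(F)(F)F)/C=C/C[C@@H]1OC(C)(C)OC1(C)C | intermediate (not isolated)
8 | (3E)-1-diazo-5-[(4S)-2,2,5,5-tetramethyl-1,3-dioxolan-4-yl]pent-3-en-2-one | [N-]=[N+]=CC(=O)/C=C/C[C@@H]1OC(C)(C)OC1(C)C | intermediate
9 | ethoxyethyne | C#COCC | starting material
10 | (3E)-5-[(4S)-2,2,5,5-tetramethyl-1,3-dioxolan-4-yl]penta-1,3-dien-1-one (vinylketene) | O=C=C/C=C/C[C@@H]1OC(C)(C)OC1(C)C | intermediate (not isolated)
11 | 3-ethoxy-4-{(1E)-3-[(4S)-2,2,5,5-tetramethyl-1,3-dioxolan-4-yl]prop-1-en-1-yl}cyclobut-2-en-1-one (both C4 epimers) | CCOC1=CC(=O)C1/C=C/C[C@@H]2OC(C)(C)OC2(C)C | intermediate (not isolated)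
12 | (3E,5E)-3-ethoxy-7-[(4S)-2,2,5,5-tetramethyl-1,3-dioxolan-4-yl]hepta-1,3,5-trien-1-one (dienylketene) | O=C=C/C(OCC)=C\C=C\C[C@@H]1OC(C)(C)OC1(C)C | intermediate (not isolated)
13 | 3-ethoxy-6-{[(4S)-2,2,5,5-tetramethyl-1,3-dioxolan-4-yl]methyl}cyclohexa-2,4-dien-1-one (both C6 epimers) | O=C1C=C(OCC)C=CC1C[C@@H]2OC(C)(C)OC2(C)C | intermediate (not isolated)
14 | 5-ethoxy-2-{[(4S)-2,2,5,5-tetramethyl-1,3-dioxolan-4-yl]methyl}phenol | CCOc1ccc(C[C@@H]2OC(C)(C)OC2(C)C)c(O)c1 | intermediate
15 | 4-bromo-5-ethoxy-2-{[(4S)-2,2,5,5-tetramethyl-1,3-dioxolan-4-yl]methyl}phenol | CCOc1cc(O)c(C[C@@H]2OC(C)(C)OC2(C)C)cc1Br | intermediate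
16 | N-methoxy-N-methylacetamide | CC(=O)N(C)OC | starting material
17 | lithium 5-ethoxy-4-lithio-2-{[(4S)-2,2,5,5-tetramethyl-1,3-dioxolan-4-yl]methyl}phenolate | CCOc1cc(O[Li])c(C[C@@H]2OC(C)(C)OC2(C)C)cc1[Li] | intermediate (not isolated)
18 | 1-(2-ethoxy-4-hydroxy-5-{[(4S)-2,2,5,5-tetramethyl-1,3-dioxolan-4-yl]methyl}phenyl)ethan-1-one | CCOc1cc(O)c(C[C@@H]2OC(C)(C)OC2(C)C)cc1C(C)=O | intermediate
19 | 1-{5-[(2S)-2,3-dihydroxy-3-methylbutyl]-2,4-dihydroxyphenyl}ethan-1-one | CC(=O)c1cc(C[C@H](O)C(C)(C)O)c(O)cc1O | intermediate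
20 | 1-[(2R)-6-hydroxy-2-(2-hydroxypropan-2-yl)-2,3-dihydro-1-benzofuran-5-yl]ethan-1-one | CC(=O)c1cc2c(cc1O)O[C@@H](C(C)(C)O)C2 | intermediate
21 | 2,2-dimethyl-3,4-dihydro-2H-chromene-6-carbaldehyde | CC1(C)CCc2cc(C=O)ccc2O1 | starting material
22 | (2E)-3-(2,2-dimethyl-3,4-dihydro-2H-chromen-6-yl)-1-[(2R)-6-hydroxy-2-(2-hydroxypropan-2-yl)-2,3-dihydro-1-benzofuran-5-yl]prop-2-en-1-one | CC1(C)CCc2cc(/C=C/C(=O)c3cc4c(cc3O)O[C@@H](C(C)(C)O)C4)ccc2O1 | target

**Count**

Total steps: 10. Longest linear sequence: 10 steps (1 to 22); 2, 5, 9, 16 and 21 enter as bought reagents.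

**Steps most likely to fail**

Step 5 (key step). The ketene intermediates may be diverted before the alkyne captures them (dimerisation, acylation of the product phenol, photodegradation of the product under the lamp), and the side chain is untested in this annulation. The fallback gives up the ring construction and uses a ready-made arene; it sets out from 1 and comes back at 14. The benzyl ether of 2-bromo-5-ethoxyphenol, 1-(benzyloxy)-2-bromo-5-ethoxybenzene F1, is converted with Mg in THF into [2-(benzyloxy)-4-ethoxyphenyl]magnesium bromide F2. Copper-catalysed (CuBr·SMe2) opening of epoxide 1 at its CH2 by F2, the same reaction type as step 1, should give (2S)-1-[2-(benzyloxy)-4-ethoxyphenyl]-3-methylbutane-2,3-diol F3 with the stereocentre untouched. Ketalisation with 2,2-dimethoxypropane and PPTS gives (4S)-4-{[2-(benzyloxy)-4-ethoxyphenyl]methyl}-2,2,5,5-tetramethyl-1,3-dioxolane F4, and hydrogenolysis (H2, Pd/C, EtOAc) of the benzyl ether returns 14.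

Step 8. The Lewis acid may ionise the tertiary carbinol carbon (elimination or a pinacol-type shift), or loss of the ethyl group may be sluggish. The fallback replaces Lewis-acid cleavage by a basic SN2 dealkylation after ring closure; it sets out from 18 and comes back at 20. Aqueous acetic acid (AcOH/H2O, 40 °C) removes only the acetonide and gives 1-{5-[(2S)-2,3-dihydroxy-3-methylbutyl]-2-ethoxy-4-hydroxyphenyl}ethan-1-one F5. Mitsunobu closure (PPh3, DIAD, THF) then gives, with inversion, 1-[(2R)-6-ethoxy-2-(2-hydroxypropan-2-yl)-2,3-dihydro-1-benzofuran-5-yl]ethan-1-one F6. Sodium ethanethiolate in DMF at about 110 °C attacks the ethyl carbon, with the ortho-acyl phenoxide as leaving group and no cationic character at the tertiary carbinol, to give 20.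

Step 9. The activated secondary carbinol may be captured by the neighbouring tertiary hydroxyl (epoxide closure) ahead of the phenoxide; reopening of that epoxide by the phenol would close the ring with overall retention and erode enantiopurity. The fallback separates activation from displacement; it sets out from 19 and comes back at 20. Benzylation of the non-chelated phenol (BnBr, K2CO3, acetone) gives 1-{4-(benzyloxy)-5-[(2S)-2,3-dihydroxy-3-methylbutyl]-2-hydroxyphenyl}ethan-1-one F7. Mesylation (MsCl, Et3N, CH2Cl2, −20 °C) of the secondary hydroxyl, the only reactive alcohol, gives (2S)-1-[5-acetyl-2-(benzyloxy)-4-hydroxyphenyl]-3-hydroxy-3-methylbutan-2-yl methanesulfonate F8. Hydrogenolysis (H2, Pd/C, EtOAc) frees the phenol to give (2S)-1-(5-acetyl-2,4-dihydroxyphenyl)-3-hydroxy-3-methylbutan-2-yl methanesulfonate F9. K2CO3 in acetone then closes O1–C2 by intramolecular Williamson displacement (5-exo-tet, inversion) to give 20; this weak base forms only the phenoxide and not the tertiary alkoxide, so the epoxide path is shut.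

**Further compounds**

F1 | step 5 | 1-(benzyloxy)-2-bromo-5-ethoxybenzene | CCOc1ccc(Br)c(OCc2ccccc2)c1
F2 | step 5 | [2-(benzyloxy)-4-ethoxyphenyl]magnesium bromide | CCOc1ccc([Mg]Br)c(OCc2ccccc2)c1
F3 | step 5 | (2S)-1-[2-(benzyloxy)-4-ethoxyphenyl]-3-methylbutane-2,3-diol | CCOc1ccc(C[C@H](O)C(C)(C)O)c(OCc2ccccc2)c1
F4 | step 5 | (4S)-4-{[2-(benzyloxy)-4-ethoxyphenyl]methyl}-2,2,5,5-tetramethyl-1,3-dioxolane | CCOc1ccc(C[C@@H]2OC(C)(C)OC2(C)C)c(OCc3ccccc3)c1
F5 | step 8 | 1-{5-[(2S)-2,3-dihydroxy-3-methylbutyl]-2-ethoxy-4-hydroxyphenyl}ethan-1-one | CCOc1cc(O)c(C[C@H](O)C(C)(C)O)cc1C(C)=O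
F6 | step 8 | 1-[(2R)-6-ethoxy-2-(2-hydroxypropan-2-yl)-2,3-dihydro-1-benzofuran-5-yl]ethan-1-one | CC(=O)c1cc2c(cc1OCC)O[C@@H](C(C)(C)O)C2
F7 | step 9 | 1-{4-(benzyloxy)-5-[(2S)-2,3-dihydroxy-3-methylbutyl]-2-hydroxyphenyl}ethan-1-one | CC(=O)c1cc(C[C@H](O)C(C)(C)O)c(OCc2ccccc2)cc1O
F8 | step 9 | (2S)-1-[5-acetyl-2-(benzyloxy)-4-hydroxyphenyl]-3-hydroxy-3-methylbutan-2-yl methanesulfonate | CC(=O)c1cc(C[C@H](OS(C)(=O)=O)C(C)(C)O)c(OCc2ccccc2)cc1O
F9 | step 9 | (2S)-1-(5-acetyl-2,4-dihydroxyphenyl)-3-hydroxy-3-methylbutan-2-yl methanesulfonate | CC(=O)c1cc(C[C@H](OS(C)(=O)=O)C(C)(C)O)c(O)cc1O
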